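**Retrosynthetic overview**

1. The strategy rests on the 2,6-dimethoxycyclohexa-2,5-dien-1-one ring: its C4 is the spiro carbon, bonded to the ring CH2 and to C2 of the 3,4,5-trimethoxyphenyl ring. It is therefore a 4-alkyl-2,6-dimethoxyphenol in oxidised form, and its two identical CH=C(OMe) arms leave the spiro carbon non-stereogenic.
2. Last disconnection: the spiro C–aryl C2 bond, formed by anodic dearomatising para (ipso) phenol–arene coupling of an open-chain 1,4-diarylbutyl benzoate. This closes the seven-membered carbocycle, the only ring that is built; both benzene rings are bought.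
3. Chain assembly: the aryl–CH(O) bond by Felkin–Anh addition of an aryl Grignard reagent to an α-methyl aldehyde; the aryl–CH2 carbon by ring-opening arylation of trans-2,3-dimethylsuccinic anhydride and deoxygenation of the resulting aryl ketone.
4. The threo CH(CH3)–CH(CH3) pair is C2-symmetric (2S,3S)-2,3-dimethylsuccinic acid from an oxazolidinone-controlled oxidative enolate homocoupling; its two carboxyl ends are homotopic, so the mono-arylation needs no desymmetrisation.

Key step: step 12

Remark on the chemistry: in the target the benzoyloxy carbon is R, the adjacent methyl-bearing carbon is S and the methyl-bearing carbon next to the ring CH2 is R; the (R)-auxiliary is assumed to direct each new C–C bond to the enolate face away from its benzyl group, as it does in alkylations.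

**Route**

Step 1
Reactants: 1 (R)-4-benzyl-3-propionyloxazolidin-2-one (two molecules)
Product: 3 (2S,3S)-1,4-bis[(R)-4-benzyl-2-oxooxazolidin-3-yl]-2,3-dimethylbutane-1,4-dione, via lithium Z-enolate 2 (not isolated)
Conditions: LiN(iPr)2 (LDA), THF, −78 °C; TiCl4, −78 °C to rt; recrystallisation
Reagents that add atoms: none
Why: Oxidative enolate homocoupling, in which TiCl4 (tetravalent titanium reduced to trivalent titanium) oxidises the chelated Evans Z-enolate by one electron and the two α-carbons join on the face away from each benzyl group, so the (R)-auxiliary should set both methyl-bearing carbons S and the C2-symmetric isomer should be freed from minor diastereomers by crystallisation.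

Step 2
Reactants: 3 (2S,3S)-bis-imide
Product: 5 (2S,3S)-2,3-dimethylsuccinic acid, via bis-peroxy acid 4 (not isolated)
Conditions: LiOH, 30% H2O2, THF/H2O, 0 °C; aq. Na2SO3; HCl to pH 1
Reagents that add atoms: hydrogen peroxide, OO
Why: Evans auxiliary cleavage with lithium hydroperoxide attacks the exocyclic imide carbonyl and is too weakly basic to enolise the α-carbons, sulfite then reduces the peracid, and the sign of rotation can be compared with that of the known (S,S)-diacid.

Step 3
Reactants: 5 (2S,3S)-2,3-dimethylsuccinic acid
Product: 6 (3S,4S)-3,4-dimethyloxolane-2,5-dione (trans-2,3-dimethylsuccinic anhydride)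
Conditions: (CF3CO)2O, CH2Cl2, 0 °C to rt; volatiles removed in vacuo, used crude
Reagents that add atoms: none
Why: Cyclodehydration of a 1,4-diacid to the five-membered anhydride under base-free conditions without heating avoids the enolisation that would epimerise the trans anhydride to the cis (meso) one.

Step 4
Reactants: 7 4-bromo-2,6-dimethoxyphenol
Product: 8 (4-bromo-2,6-dimethoxyphenoxy)triisopropylsilane
Conditions: TIPSOTf, 2,6-lutidine, CH2Cl2, 0 °C to rt
Reagents that add atoms: triisopropylsilyl trifluoromethanesulfonate, CC(C)[Si](C(C)C)(C(C)C)OS(=O)(=O)C(F)(F)F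
Why: O-Silylation of a hindered phenol with a silyl triflate and a hindered pyridine base gives an aryl silyl ether that should survive the Grignard, hydrogenolysis, borane and oxidation steps and still leave with fluoride.

Step 5
Reactants: 8 (4-bromo-2,6-dimethoxyphenoxy)triisopropylsilane; 6 (3S,4S)-trans-2,3-dimethylsuccinic anhydride
Product: 10 (2S,3S)-4-[3,5-dimethoxy-4-(triisopropylsilyloxy)phenyl]-2,3-dimethyl-4-oxobutanoic acid, via arylmagnesium bromide 9 (not isolated)
Conditions: 8, Mg turnings (I2 cat.), THF, 50 °C; added to 6 (1.3 equiv), THF, −78 to −20 °C; 1 M HCl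
Reagents that add atoms: none
Why: Grignard formation by magnesium insertion (chosen because halogen–magnesium exchange is slow on so electron-rich a bromide) followed by ring-opening acylation of the cyclic anhydride, in which the carboxylate-bearing adduct formed at −78 °C should resist a second addition and, since a C2 axis exchanges the two carbonyls, either attack gives the same (2S,3S) keto acid.

Step 6
Reactants: 10 (2S,3S)-keto acid
Product: 12 (2S,3R)-4-[3,5-dimethoxy-4-(triisopropylsilyloxy)phenyl]-2,3-dimethylbutanoic acid, via benzylic hydroxy acid 11 (not isolated)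
Conditions: H2 (3 atm), 10% Pd/C, AcOH, 40 °C
Reagents that add atoms: none
Why: Catalytic hydrogenation of the aryl ketone to the benzylic alcohol and hydrogenolysis of its C–O bond, both eased by the para silyloxy donor and acetic acid, should give the methylene without touching either stereocentre (C3 becomes R only through a change of substituent priority), and the diastereomeric purity is checked here because the ketone α-carbon is the one centre that could enolise.

Step 7
Reactants: 12 (2S,3R)-arylbutanoic acid
Product: 13 (2S,3R)-4-[3,5-dimethoxy-4-(triisopropylsilyloxy)phenyl]-2,3-dimethylbutan-1-ol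
Conditions: BH3·SMe2, THF, 0 °C to rt; MeOH quench
Reagents that add atoms: none
Why: Borane reduction of a carboxylic acid to the primary alcohol runs under non-basic conditions with no enolisable intermediate, so C2 keeps its configuration and the silyl ether is untouched.

Step 8
Reactants: 13 (2S,3R)-primary alcohol
Product: 14 (2S,3R)-4-[3,5-dimethoxy-4-(triisopropylsilyloxy)phenyl]-2,3-dimethylbutanal
Conditions: Dess–Martin periodinane, NaHCO3, CH2Cl2, 0 °C to rt; filtered, concentrated and used at once without chromatography
Reagents that add atoms: none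
Why: Dess–Martin oxidation stops at the aldehyde under buffered, near-neutral conditions that should not epimerise the α-methyl stereocentre.

Step 9
Reactants: 15 5-bromo-1,2,3-trimethoxybenzene; 14 (2S,3R)-aldehyde
Product: 17 (1R,2S,3R)-4-[3,5-dimethoxy-4-(triisopropylsilyloxy)phenyl]-2,3-dimethyl-1-(3,4,5-trimethoxyphenyl)butan-1-ol, via trimethoxyphenylmagnesium bromide 16 (not isolated)
Conditions: 15, Mg turnings (I2 cat.), THF, reflux; then 14, THF/CH2Cl2, −78 °C; aq. NH4Cl; chromatography
Reagents that add atoms: none
Why: Grignard 1,2-addition under Felkin–Anh control, with the sec-alkyl branch anti to the incoming aryl group and attack past the α-hydrogen, should favour the 1,2-syn carbinol with the new centre R, and the minor 1S epimer is removed by chromatography.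

Step 10
Reactants: 17 (1R,2S,3R)-carbinol; 18 benzoyl chloride
Product: 19 (1R,2S,3R)-4-[3,5-dimethoxy-4-(triisopropylsilyloxy)phenyl]-2,3-dimethyl-1-(3,4,5-trimethoxyphenyl)butyl benzoate
Conditions: pyridine, DMAP (cat.), CH2Cl2, 0 °C to rt
Reagents that add atoms: none
Why: DMAP-catalysed O-acylation with an acyl chloride forms the ester at oxygen, so the C1–O bond is not broken and the R configuration is retained.

Step 11
Reactants: 19 silyl-protected benzoate
Product: 20 (1R,2S,3R)-4-(4-hydroxy-3,5-dimethoxyphenyl)-2,3-dimethyl-1-(3,4,5-trimethoxyphenyl)butyl benzoate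
Conditions: Bu4NF, AcOH (1:1), THF, 0 °C
Reagents that add atoms: none
Why: Fluoride-driven desilylation of the aryl silyl ether, buffered with acetic acid so that the phenoxide is protonated as it forms, should leave the benzoate in place.

Step 12
Reactants: 20 free phenol
Product: 22 target CNP0201356.1 (spirodienone benzoate), via phenoxonium cation 21 (not isolated)
Conditions: undivided cell, graphite anode, platinum cathode, constant current (about 2 mA cm−2, 2.0–2.2 F mol−1), nBu4NBF4 (0.1 M), 2,6-lutidine (2 equiv), HFIP/CH2Cl2 (4:1), 0 °C
Reagents that add atoms: none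
Why: Two-electron anodic oxidation of the phenol with loss of the O–H proton gives phenoxonium cation 21, stabilised by its two ortho methoxy groups and by hydrogen bonding to HFIP; C2 of the tethered 3,4,5-trimethoxyphenyl ring, ortho and para to methoxy groups, adds to the cationic para carbon, and loss of the ring proton restores the benzenoid ring while the phenol ring stays as the 2,6-dimethoxycyclohexa-2,5-dienone. The closest known reaction type is the intramolecular oxidative para-phenol–arene (ipso) coupling to spirocyclohexadienones, run anodically or with trivalent iodine reagents in fluorinated alcohols, seven-membered spiro rings included. The seven-membered carbocycle closes in 7-exo-trig mode as an intramolecular Friedel–Crafts alkylation at the para carbon that carries the benzylic CH2. No stereocentre is created, because the two arms of the spiro carbon are identical, and the three existing centres are not enolisable and lie away from the bonds made. The step needs ipso C–C coupling to win over benzylic deprotonation to a quinone methide, over solvent capture and over acid-induced dienone–phenol rearrangement to the eight-membered biaryl. The substrate and medium secure this: both phenol ortho positions carry methoxy groups, C2 and C6 of the nucleophilic ring are equivalent, the benzylic oxygen is a benzoate and cannot close a spiro ether, HFIP is non-nucleophilic, and the lutidine buffer with a charge limit near 2 F per mol keeps the medium non-acidic and spares the less oxidisable dienone.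

**Compound list**

1 | (R)-4-benzyl-3-propionyloxazolidin-2-one | CCC(=O)N1[C@H](Cc2ccccc2)COC1=O | starting material
2 | lithium Z-enolate of 1 (not isolated) | C/C=C(\[O-])N1[C@H](Cc2ccccc2)COC1=O.[Li+] | intermediate
3 | (2S,3S)-1,4-bis[(R)-4-benzyl-2-oxooxazolidin-3-yl]-2,3-dimethylbutane-1,4-dione | O=C1OC[C@@H](Cc2ccccc2)N1C(=O)[C@@H](C)[C@H](C)C(=O)N1[C@H](Cc2ccccc2)COC1=O | intermediate
4 | (2S,3S)-2,3-dimethylbutanediperoxoic acid (bis-peroxy acid, not isolated) | OOC(=O)[C@@H](C)[C@H](C)C(=O)OO | intermediate
5 | (2S,3S)-2,3-dimethylsuccinic acid | OC(=O)[C@@H](C)[C@H](C)C(=O)O | intermediate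
6 | (3S,4S)-3,4-dimethyloxolane-2,5-dione (trans-2,3-dimethylsuccinic anhydride) | C[C@@H]1C(=O)OC(=O)[C@H]1C | intermediate
7 | 4-bromo-2,6-dimethoxyphenol | COc1cc(Br)cc(OC)c1O | starting material
8 | (4-bromo-2,6-dimethoxyphenoxy)triisopropylsilane | COc1cc(Br)cc(OC)c1O[Si](C(C)C)(C(C)C)C(C)C | intermediate
9 | [3,5-dimethoxy-4-(triisopropylsilyloxy)phenyl]magnesium bromide (not isolated) | COc1cc([Mg]Br)cc(OC)c1O[Si](C(C)C)(C(C)C)C(C)C | intermediate
10 | (2S,3S)-4-[3,5-dimethoxy-4-(triisopropylsilyloxy)phenyl]-2,3-dimethyl-4-oxobutanoic acid | COc1cc(C(=O)[C@@H](C)[C@H](C)C(=O)O)cc(OC)c1O[Si](C(C)C)(C(C)C)C(C)C | intermediate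
11 | (2S,3S)-4-[3,5-dimethoxy-4-(triisopropylsilyloxy)phenyl]-4-hydroxy-2,3-dimethylbutanoic acid (C4 epimers, not isolated) | COc1cc(C(O)[C@@H](C)[C@H](C)C(=O)O)cc(OC)c1O[Si](C(C)C)(C(C)C)C(C)C | intermediate
12 | (2S,3R)-4-[3,5-dimethoxy-4-(triisopropylsilyloxy)phenyl]-2,3-dimethylbutanoic acid | COc1cc(C[C@@H](C)[C@H](C)C(=O)O)cc(OC)c1O[Si](C(C)C)(C(C)C)C(C)C | intermediate
13 | (2S,3R)-4-[3,5-dimethoxy-4-(triisopropylsilyloxy)phenyl]-2,3-dimethylbutan-1-ol | COc1cc(C[C@@H](C)[C@H](C)CO)cc(OC)c1O[Si](C(C)C)(C(C)C)C(C)C | intermediate
14 | (2S,3R)-4-[3,5-dimethoxy-4-(triisopropylsilyloxy)phenyl]-2,3-dimethylbutanal | COc1cc(C[C@@H](C)[C@H](C)C=O)cc(OC)c1O[Si](C(C)C)(C(C)C)C(C)C | intermediate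
15 | 5-bromo-1,2,3-trimethoxybenzene | COc1cc(Br)cc(OC)c1OC | starting material
16 | (3,4,5-trimethoxyphenyl)magnesium bromide (not isolated) | COc1cc([Mg]Br)cc(OC)c1OC | intermediate
17 | (1R,2S,3R)-4-[3,5-dimethoxy-4-(triisopropylsilyloxy)phenyl]-2,3-dimethyl-1-(3,4,5-trimethoxyphenyl)butan-1-ol | COc1cc(C[C@@H](C)[C@H](C)[C@@H](O)c2cc(OC)c(OC)c(OC)c2)cc(OC)c1O[Si](C(C)C)(C(C)C)C(C)C | intermediate
18 | benzoyl chloride | O=C(Cl)c1ccccc1 | starting material
19 | (1R,2S,3R)-4-[3,5-dimethoxy-4-(triisopropylsilyloxy)phenyl]-2,3-dimethyl-1-(3,4,5-trimethoxyphenyl)butyl benzoate | COc1cc(C[C@@H](C)[C@H](C)[C@@H](OC(=O)c2ccccc2)c2cc(OC)c(OC)c(OC)c2)cc(OC)c1O[Si](C(C)C)(C(C)C)C(C)C | intermediate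
20 | (1R,2S,3R)-4-(4-hydroxy-3,5-dimethoxyphenyl)-2,3-dimethyl-1-(3,4,5-trimethoxyphenyl)butyl benzoate | COc1cc(C[C@@H](C)[C@H](C)[C@@H](OC(=O)c2ccccc2)c2cc(OC)c(OC)c(OC)c2)cc(OC)c1O | intermediate
21 | phenoxonium cation of 20, drawn with the charge on the para carbon (not isolated) | COC1=C[C+](C[C@@H](C)[C@H](C)[C@@H](OC(=O)c2ccccc2)c2cc(OC)c(OC)c(OC)c2)C=C(OC)C1=O | intermediate
22 | CNP0201356.1: (7R,8S,9R)-2,3,4,3',5'-pentamethoxy-7,8-dimethyl-4'-oxo-6,7,8,9-tetrahydrospiro[benzo[7]annulene-5,1'-cyclohexa-2',5'-dien]-9-yl benzoate | COC1=CC2(C=C(OC)C1=O)C[C@@H](C)[C@H](C)[C@@H](OC(=O)c1ccccc1)c1cc(OC)c(OC)c(OC)c12 | target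

**Step count**

Total steps: 12. Longest linear sequence: 11 steps (steps 1–3 and 5–12 from compound 1; step 4 is the one-step side branch from 7).

**Steps most likely to fail**

Step 12 (anodic spirocyclisation). The oxidised phenol may lose a benzylic proton and collapse to a quinone methide, or the benzylic benzoate may solvolyse in HFIP. The product may also be over-oxidised at the electrode, or suffer acid-triggered aryl migration (dienone–phenol rearrangement) in the anode layer. The fallback sets out from phenol 20 and comes back at 22. It replaces electron transfer at an electrode by an inner-sphere oxidant, PhI(OAc)2 (trivalent iodine), added in portions to 20 in HFIP over solid NaHCO3 at −20 °C. Ligand exchange at iodine gives an aryloxy-iodane that ionises within the solvent cage and is trapped by the tethered arene at low, uniform oxidant concentration with no electrode-surface acidity. No new compound lies on this path.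

Step 9 (aryl addition to the α-methyl aldehyde). Facial selectivity may be poor, because the methyl versus sec-alkyl difference gives only a weak Felkin–Anh bias, and the basic Grignard reagent may enolise the aldehyde. The fallback sets out from 17, taken as the unseparated mixture with its C1 epimer, and comes back at 17. It moves stereocontrol from the substrate to a reagent. Dess–Martin oxidation of the mixture gives a single ketone, (2S,3R)-4-[3,5-dimethoxy-4-(triisopropylsilyloxy)phenyl]-2,3-dimethyl-1-(3,4,5-trimethoxyphenyl)butan-1-one F1. Reduction with enantiopure 2-methyl-CBS-oxazaborolidine and BH3·SMe2, with the aryl group as the large substituent and the catalyst enantiomer chosen for the required face, should then deliver hydride to give the 1R carbinol 17. This sense is opposite to the substrate's own Felkin preference for hydride, so the reagent must dominate.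

Step 1 (oxidative homocoupling). The radical-type dimerisation may show low diastereoselectivity and low conversion through protonation back to 1 or α-chlorination. The fallback sets out from 1, as its lithium enolate 2, and comes back at diacid 5. It forms the C2–C3 bond by an SN2 alkylation in place of the oxidative coupling. Enolate 2 is alkylated at −78 °C with benzyl (S)-2-(trifluoromethylsulfonyloxy)propanoate F2, made from commercial benzyl (S)-lactate with Tf2O and 2,6-lutidine. Inversion at the lactate carbon and auxiliary control at the enolate carbon should give (R)-4-benzyl-3-[(2S,3S)-4-(benzyloxy)-2,3-dimethyl-4-oxobutanoyl]oxazolidin-2-one F3. Hydrogenolysis (H2, 10% Pd/C, EtOAc) gives (2S,3S)-4-[(R)-4-benzyl-2-oxooxazolidin-3-yl]-2,3-dimethyl-4-oxobutanoic acid F4, and LiOH/H2O2 cleavage as in step 2 gives 5.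

**Further compounds**

F0 | step 12 | none | none
F1 | step 9 | (2S,3R)-4-[3,5-dimethoxy-4-(triisopropylsilyloxy)phenyl]-2,3-dimethyl-1-(3,4,5-trimethoxyphenyl)butan-1-one | COc1cc(C[C@@H](C)[C@H](C)C(=O)c2cc(OC)c(OC)c(OC)c2)cc(OC)c1O[Si](C(C)C)(C(C)C)C(C)C
F2 | step 1 | benzyl (S)-2-(trifluoromethylsulfonyloxy)propanoate | C[C@H](OS(=O)(=O)C(F)(F)F)C(=O)OCc1ccccc1
F3 | step 1 | (R)-4-benzyl-3-[(2S,3S)-4-(benzyloxy)-2,3-dimethyl-4-oxobutanoyl]oxazolidin-2-one | O=C(OCc1ccccc1)[C@@H](C)[C@H](C)C(=O)N1[C@H](Cc2ccccc2)COC1=O
F4 | step 1 | (2S,3S)-4-[(R)-4-benzyl-2-oxooxazolidin-3-yl]-2,3-dimethyl-4-oxobutanoic acid | OC(=O)[C@@H](C)[C@H](C)C(=O)N1[C@H](Cc2ccccc2)COC1=O
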